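The acylhydroquinone ring is made last. Its pattern, a ketone on C1′ with oxygens on C2′ and C5′ of the benzene ring, is cut into 2-methoxyfuran (C2′ to C5′ and both aryl oxygens) and a terminal ynone whose alkyne carbons become C1′ and C6′. One thermal cycloaddition with ring-opening aromatisation forms C1′–C2′ and C5′–C6′ and gives the arene with methoxy ortho and hydroxyl meta to the acyl group. The precursor is the finished (R)-oxepene, built from (R)-malic acid by acetal-controlled allylation, etherification and ring-closing metathesis. It carries the ynone arm, a silyl-protected side chain and a 4-methoxybenzyl ester.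

Key step: step 15

Remark on the chemistry: the carboxyl group is carried as a 4-methoxybenzyl ester, not a methyl ester. A final saponification would also cleave the coumarate ester and expose the β-alkoxy aryl ketone to base-induced opening of the oxepene. Compounds 23 and 26 are transient and form as mixtures at their short-lived new stereocentres.

Step 1
Reactants: 1 5-bromo-2-methylpent-2-ene
Product: 2 (2E)-5-bromo-2-methylpent-2-en-1-ol
Conditions: SeO2 (cat.), t-BuOOH, salicylic acid (cat.), CH2Cl2, 0 °C to rt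
Reagents that add atoms: tert-butyl hydroperoxide, CC(C)(C)OO
Why: Riley-type allylic oxidation (ene reaction, then [2,3]-sigmatropic shift, t-BuOOH as terminal oxidant) should attack the (E)-methyl group at the disubstituted end of the trisubstituted olefin, which fixes the (E)-geometry that the side chain keeps to the end.

Step 2
Reactants: 2 (2E)-5-bromo-2-methylpent-2-en-1-ol
Product: 3 {[(2E)-5-bromo-2-methylpent-2-en-1-yl]oxy}(tert-butyl)dimethylsilane
Conditions: TBSCl, imidazole, CH2Cl2, 0 °C to rt
Reagents that add atoms: tert-butyldimethylsilyl chloride, CC(C)(C)[Si](C)(C)Cl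
Why: Standard imidazole-assisted silylation of a primary alcohol masks the hydroxyl group for the organomagnesium chemistry that follows.

Step 3
Reactants: 3 silyl ether bromide; 4 prop-2-yn-1-ol
Product: 6 (5E)-7-[(tert-butyldimethylsilyl)oxy]-6-methyl-2-methylidenehept-5-en-1-ol, via Grignard reagent 5 (not isolated)
Conditions: Mg, THF, 40 °C; then 4 (0.4 equiv), CuI (10 mol %), THF, –20 °C to rt; aq NH4Cl
Reagents that add atoms: none
Why: Copper-catalysed anti-carbomagnesiation of the propargylic magnesium alkoxide should place the alkyl group on the internal alkyne carbon through a five-membered alkenylmagnesium chelate, whose protonation leaves the 2-substituted allylic alcohol; one equivalent of 5 is spent on the hydroxyl proton.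

Step 4
Reactants: 6 allylic alcohol
Product: 7 {[(2E)-6-(bromomethyl)-2-methylhepta-2,6-dien-1-yl]oxy}(tert-butyl)dimethylsilane
Conditions: CBr4, PPh3, CH2Cl2, 0 °C
Reagents that add atoms: carbon tetrabromide, BrC(Br)(Br)Br
Why: Appel bromination should convert the primary allylic alcohol by SN2 displacement of the oxyphosphonium group under neutral conditions that leave the silyl ether and both olefins alone.

Step 5
Reactants: 8 (R)-malic acid
Product: 9 2-[(2R,4R)-2-tert-butyl-5-oxo-1,3-dioxolan-4-yl]acetic acid (cis)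
Conditions: pivalaldehyde, TsOH·H2O (cat.), H2SO4 (cat.), pentane, reflux with water separator; recrystallisation
Reagents that add atoms: pivalaldehyde, CC(C)(C)C=O
Why: Acid-catalysed acetalisation of the α-hydroxy acid unit with removal of water should give the cis-dioxolanone as the thermodynamic, crystalline isomer, so the new acetal centre (2R) is set by the existing C2 centre of malic acid.

Step 6
Reactants: 9 cis-dioxolanone acid; 10 allyl bromide
Product: 12 2-[(2R,4R)-2-tert-butyl-5-oxo-4-(prop-2-en-1-yl)-1,3-dioxolan-4-yl]acetic acid, via dilithium enolate carboxylate 11 (not isolated)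
Conditions: LiN(SiMe3)2 (2.2 equiv), THF, –78 °C; 10, –78 to –20 °C; 1 M HCl
Reagents that add atoms: none
Why: Self-regeneration of the stereocentre: the planar enolate of 11 should be alkylated by allyl bromide on the face opposite the tert-butyl group of the acetal centre, so allyl takes the place of the former hydrogen and the quaternary centre is formed with retention as (4R).

Step 7
Reactants: 12 allylated dioxolanone acid
Product: 13 2-[(2R,4R)-2-tert-butyl-5-oxo-4-(prop-2-en-1-yl)-1,3-dioxolan-4-yl]-N-methoxy-N-methylacetamide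
Conditions: MeNHOMe·HCl, EDC·HCl, HOBt (cat.), N-methylmorpholine, CH2Cl2, 0 °C to rt
Reagents that add atoms: N,O-dimethylhydroxylamine hydrochloride, Cl.CNOC
Why: Carbodiimide-mediated amide coupling should turn the free acetic acid arm into the Weinreb amide, while the hindered dioxolanone carbonyl is not attacked by the weakly nucleophilic amine.

Step 8
Reactants: 13 allyl Weinreb amide
Product: 15 2-[(2R,4R)-2-tert-butyl-4-(3-hydroxypropyl)-5-oxo-1,3-dioxolan-4-yl]-N-methoxy-N-methylacetamide, via B-alkyl-9-borabicyclononane 14 (not isolated)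
Conditions: 9-BBN, THF, 0 °C to rt; then H2O2, aq NaOAc, 0 °C
Reagents that add atoms: hydrogen peroxide, OO
Why: Hydroboration–oxidation with the bulky borane should be selective for the terminal carbon of the allyl group and leave the amide and acylal carbonyls alone, and the buffered peroxide work-up spares the dioxolanone.

Step 9
Reactants: 15 primary alcohol
Product: 16 2-[(2R,4R)-2-tert-butyl-5-oxo-4-(3-oxopropyl)-1,3-dioxolan-4-yl]-N-methoxy-N-methylacetamide
Conditions: Dess–Martin periodinane, CH2Cl2, 0 °C to rt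
Reagents that add atoms: none
Why: Dess–Martin oxidation should stop cleanly at the aldehyde under neutral conditions.

Step 10
Reactants: 16 aldehyde
Product: 17 2-[(2R,4R)-4-(but-3-en-1-yl)-2-tert-butyl-5-oxo-1,3-dioxolan-4-yl]-N-methoxy-N-methylacetamide
Conditions: Ph3PCH3Br, KN(SiMe3)2, THF, 0 °C; then 16, –78 to 0 °C
Reagents that add atoms: methyltriphenylphosphonium bromide, [Br-].C[P+](c1ccccc1)(c1ccccc1)c1ccccc1
Why: Wittig methylenation with the salt-free ylide should convert the aldehyde into the terminal olefin, the ester-type carbonyl groups being inert to the ylide at low temperature; this completes the one-carbon extension of allyl to but-3-enyl.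

Step 11
Reactants: 17 butenyl dioxolanone
Product: 18 4-methoxybenzyl (2R)-2-hydroxy-2-{2-[methoxy(methyl)amino]-2-oxoethyl}hex-5-enoate
Conditions: 4-methoxybenzyl alcohol (3 equiv), NaH (0.3 equiv), THF, 0 °C to rt; aq NH4Cl
Reagents that add atoms: 4-methoxybenzyl alcohol, COc1ccc(CO)cc1
Why: Alkoxide-catalysed transesterification of the activated acylal carbonyl should open the dioxolanone, release pivalaldehyde and uncover the tertiary alcohol as its 4-methoxybenzyl ester without touching the quaternary centre.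

Step 12
Reactants: 18 tertiary hydroxy ester; 7 allylic bromide
Product: 20 4-methoxybenzyl (2R)-2-({(5E)-7-[(tert-butyldimethylsilyl)oxy]-6-methyl-2-methylidenehept-5-en-1-yl}oxy)-2-{2-[methoxy(methyl)amino]-2-oxoethyl}hex-5-enoate, via sodium alkoxide 19 (not isolated)
Conditions: NaH (1.3 equiv), DMF, 0 °C; then 7, Bu4NI (10 mol %), 0 °C to rt
Reagents that add atoms: none
Why: Williamson etherification: the tertiary alkoxide should displace the reactive primary allylic bromide (SN2, iodide catalysis), and an amide enolate is too poor a leaving group for retro-aldol cleavage to compete.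

Step 13
Reactants: 20 diene ether
Product: 21 4-methoxybenzyl (2R)-6-{(3E)-5-[(tert-butyldimethylsilyl)oxy]-4-methylpent-3-en-1-yl}-2-{2-[methoxy(methyl)amino]-2-oxoethyl}-2,3,4,7-tetrahydrooxepine-2-carboxylate
Conditions: second-generation Grubbs catalyst RuCl2(=CHPh)(PCy3)(H2IMes) (5 mol %), CH2Cl2 (5 mM), 40 °C
Reagents that add atoms: none
Why: Ring-closing metathesis between the monosubstituted and the 1,1-disubstituted olefin should close the seven-membered ether with its trisubstituted ring olefin, helped by the quaternary centre, while the hindered trisubstituted side-chain olefin stays out of the catalytic cycle.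

Step 14
Reactants: 21 oxepene Weinreb amide; 22 ethynylmagnesium bromide
Product: 24 4-methoxybenzyl (2R)-6-{(3E)-5-[(tert-butyldimethylsilyl)oxy]-4-methylpent-3-en-1-yl}-2-(2-oxobut-3-yn-1-yl)-2,3,4,7-tetrahydrooxepine-2-carboxylate, via magnesium hemiaminal chelate 23 (not isolated)
Conditions: 22 (4 equiv), THF, 0 °C; inverse quench into cold 1 M HCl
Reagents that add atoms: none
Why: Weinreb ketone synthesis: the chelated tetrahedral adduct 23 should resist a second addition and collapse to the terminal ynone only on acidic quench, which also keeps the released amine protonated so that it cannot add to the ynone.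

Step 15
Reactants: 24 oxepene terminal ynone; 25 2-methoxyfuran
Product: 27 4-methoxybenzyl (2R)-6-{(3E)-5-[(tert-butyldimethylsilyl)oxy]-4-methylpent-3-en-1-yl}-2-[2-(5-hydroxy-2-methoxyphenyl)-2-oxoethyl]-2,3,4,7-tetrahydrooxepine-2-carboxylate, via oxanorbornadiene cycloadduct 26 (not isolated)
Conditions: 25 (3 equiv), toluene, 50 °C, dark; then SiO2, rt
Reagents that add atoms: none
Why: The electron-rich furan 25 (diene) and the electron-poor ynone 24 (dienophile) should combine in a polarised, asynchronous Diels–Alder addition in which the unsubstituted furan C5 bonds to the terminal alkyne carbon and the methoxy-bearing C2 to the acyl-bearing carbon, giving 26. In 26 the bridging C–O bond at the methoxy ketal carbon is pushed open by the methoxy lone pair and pulled by the vinylogous ketone, and loss of the former furan C5 proton with tautomerisation gives the phenol; the closest known reaction type is the cycloaddition and ring-opening aromatisation of 2-alkoxyfurans with acetylenic ketones and esters to 4-alkoxyphenols. The benzene ring is closed by an intermolecular [4+2] cycloaddition that makes C1′–C2′ and C5′–C6′ in one operation, followed by opening of the oxygen bridge. No stereocentre is created, since the bridgehead centres of 26 vanish on aromatisation, and the C2 centre of the oxepene is not touched. The step needs regioselectivity (methoxy ortho, hydroxyl meta to the acyl group), which the donor on furan C2 and the acceptor on the alkyne secure, and chemoselectivity for cycloaddition over conjugate addition, which the absence of free hydroxyl groups in 24 and the neutral, base-free conditions secure; the same conditions spare the β-alkoxy ketone from elimination.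

Step 16
Reactants: 27 aryl ketone silyl ether
Product: 28 4-methoxybenzyl (2R)-2-[2-(5-hydroxy-2-methoxyphenyl)-2-oxoethyl]-6-[(3E)-5-hydroxy-4-methylpent-3-en-1-yl]-2,3,4,7-tetrahydrooxepine-2-carboxylate
Conditions: HF·pyridine, pyridine, THF, 0 °C to rt
Reagents that add atoms: none
Why: Fluoride-mediated desilylation under buffered, mildly acidic conditions should free the primary allylic alcohol without base, so the β-alkoxy ketone and the benzylic ester are not endangered.

Step 17
Reactants: 28 allylic alcohol; 29 (2E)-3-(4-hydroxyphenyl)prop-2-enoic acid (p-coumaric acid)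
Product: 30 4-methoxybenzyl (2R)-2-[2-(5-hydroxy-2-methoxyphenyl)-2-oxoethyl]-6-[(3E)-5-{[(2E)-3-(4-hydroxyphenyl)prop-2-enoyl]oxy}-4-methylpent-3-en-1-yl]-2,3,4,7-tetrahydrooxepine-2-carboxylate
Conditions: 29 (1.5 equiv), PPh3, DIAD (added last), THF, 0 °C
Reagents that add atoms: none
Why: Mitsunobu esterification: the carboxylic acid, far more acidic than any phenol present, should be the pronucleophile that displaces the activated primary allylic alcohol by SN2, so the phenols need no protection and no base is used.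

Step 18
Reactants: 30 coumarate ester
Product: 31 (2R)-2-[2-(2,5-dihydroxyphenyl)-2-oxoethyl]-6-[(3E)-5-{[(2E)-3-(4-hydroxyphenyl)prop-2-enoyl]oxy}-4-methylpent-3-en-1-yl]-2,3,4,7-tetrahydrooxepine-2-carboxylic acid (CNP0602535.1)
Conditions: BCl3 (6 equiv), C6HMe5 (5 equiv), CH2Cl2, –78 to –20 °C; MeOH, then pH 4 phosphate buffer
Reagents that add atoms: none
Why: Lewis-acid dealkylation: BCl3 held in a six-membered chelate between the ketone and the ortho-methoxy oxygen should cleave that methyl ether and at the same time ionise the 4-methoxybenzyl ester, whose cation is trapped by pentamethylbenzene in a Friedel–Crafts alkylation; the low temperature is meant to spare the allylic ester and the allylic ring ether.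

Compound list
1 | 5-bromo-2-methylpent-2-ene | CC(C)=CCCBr | starting material
2 | (2E)-5-bromo-2-methylpent-2-en-1-ol | C/C(=C\CCBr)CO | intermediate
3 | {[(2E)-5-bromo-2-methylpent-2-en-1-yl]oxy}(tert-butyl)dimethylsilane | C/C(=C\CCBr)CO[Si](C)(C)C(C)(C)C | intermediate
4 | prop-2-yn-1-ol (propargyl alcohol) | C#CCO | starting material
5 | {(3E)-5-[(tert-butyldimethylsilyl)oxy]-4-methylpent-3-en-1-yl}magnesium bromide | C/C(=C\CC[Mg]Br)CO[Si](C)(C)C(C)(C)C | intermediate
6 | (5E)-7-[(tert-butyldimethylsilyl)oxy]-6-methyl-2-methylidenehept-5-en-1-ol | C/C(=C\CCC(=C)CO)CO[Si](C)(C)C(C)(C)C | intermediate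
7 | {[(2E)-6-(bromomethyl)-2-methylhepta-2,6-dien-1-yl]oxy}(tert-butyl)dimethylsilane | C/C(=C\CCC(=C)CBr)CO[Si](C)(C)C(C)(C)C | intermediate
8 | (R)-malic acid, (2R)-2-hydroxybutanedioic acid | O[C@H](CC(=O)O)C(=O)O | starting material
9 | 2-[(2R,4R)-2-tert-butyl-5-oxo-1,3-dioxolan-4-yl]acetic acid (tert-butyl and CH2CO2H cis) | CC(C)(C)[C@@H]1O[C@H](CC(=O)O)C(=O)O1 | intermediate
10 | allyl bromide (3-bromoprop-1-ene) | C=CCBr | starting material
11 | dilithium (2R)-2-tert-butyl-5-(carboxylatomethyl)-1,3-dioxol-4-olate | [Li+].[Li+].CC(C)(C)[C@@H]1OC(CC(=O)[O-])=C([O-])O1 | intermediate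
12 | 2-[(2R,4R)-2-tert-butyl-5-oxo-4-(prop-2-en-1-yl)-1,3-dioxolan-4-yl]acetic acid | CC(C)(C)[C@@H]1O[C@](CC=C)(CC(=O)O)C(=O)O1 | intermediate
13 | 2-[(2R,4R)-2-tert-butyl-5-oxo-4-(prop-2-en-1-yl)-1,3-dioxolan-4-yl]-N-methoxy-N-methylacetamide | CC(C)(C)[C@@H]1O[C@](CC=C)(CC(=O)N(C)OC)C(=O)O1 | intermediate
14 | 2-{(2R,4R)-4-[3-(9-borabicyclo[3.3.1]nonan-9-yl)propyl]-2-tert-butyl-5-oxo-1,3-dioxolan-4-yl}-N-methoxy-N-methylacetamide | CC(C)(C)[C@@H]1O[C@](CCCB2C3CCCC2CCC3)(CC(=O)N(C)OC)C(=O)O1 | intermediate
15 | 2-[(2R,4R)-2-tert-butyl-4-(3-hydroxypropyl)-5-oxo-1,3-dioxolan-4-yl]-N-methoxy-N-methylacetamide | CC(C)(C)[C@@H]1O[C@](CCCO)(CC(=O)N(C)OC)C(=O)O1 | intermediate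
16 | 2-[(2R,4R)-2-tert-butyl-5-oxo-4-(3-oxopropyl)-1,3-dioxolan-4-yl]-N-methoxy-N-methylacetamide | CC(C)(C)[C@@H]1O[C@](CCC=O)(CC(=O)N(C)OC)C(=O)O1 | intermediate
17 | 2-[(2R,4R)-4-(but-3-en-1-yl)-2-tert-butyl-5-oxo-1,3-dioxolan-4-yl]-N-methoxy-N-methylacetamide | CC(C)(C)[C@@H]1O[C@](CCC=C)(CC(=O)N(C)OC)C(=O)O1 | intermediate
18 | 4-methoxybenzyl (2R)-2-hydroxy-2-{2-[methoxy(methyl)amino]-2-oxoethyl}hex-5-enoate | C=CCC[C@@](O)(CC(=O)N(C)OC)C(=O)OCc1ccc(OC)cc1 | intermediate
19 | sodium (2R)-1-[(4-methoxybenzyl)oxy]-2-{2-[methoxy(methyl)amino]-2-oxoethyl}-1-oxohex-5-en-2-olate | [Na+].C=CCC[C@@]([O-])(CC(=O)N(C)OC)C(=O)OCc1ccc(OC)cc1 | intermediate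
20 | 4-methoxybenzyl (2R)-2-({(5E)-7-[(tert-butyldimethylsilyl)oxy]-6-methyl-2-methylidenehept-5-en-1-yl}oxy)-2-{2-[methoxy(methyl)amino]-2-oxoethyl}hex-5-enoate | C=CCC[C@@](OCC(=C)CC/C=C(\C)CO[Si](C)(C)C(C)(C)C)(CC(=O)N(C)OC)C(=O)OCc1ccc(OC)cc1 | intermediate
21 | 4-methoxybenzyl (2R)-6-{(3E)-5-[(tert-butyldimethylsilyl)oxy]-4-methylpent-3-en-1-yl}-2-{2-[methoxy(methyl)amino]-2-oxoethyl}-2,3,4,7-tetrahydrooxepine-2-carboxylate | C/C(=C\CCC1=CCC[C@@](CC(=O)N(C)OC)(C(=O)OCc2ccc(OC)cc2)OC1)CO[Si](C)(C)C(C)(C)C | intermediate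
22 | ethynylmagnesium bromide | C#C[Mg]Br | starting material
23 | bromomagnesium hemiaminal from 21 and 22: the amide carbon carries OMgBr, ethynyl and N(OMe)Me (new centre as a mixture) | C/C(=C\CCC1=CCC[C@@](CC(O[Mg]Br)(C#C)N(C)OC)(C(=O)OCc2ccc(OC)cc2)OC1)CO[Si](C)(C)C(C)(C)C | intermediate
24 | 4-methoxybenzyl (2R)-6-{(3E)-5-[(tert-butyldimethylsilyl)oxy]-4-methylpent-3-en-1-yl}-2-(2-oxobut-3-yn-1-yl)-2,3,4,7-tetrahydrooxepine-2-carboxylate | C/C(=C\CCC1=CCC[C@@](CC(=O)C#C)(C(=O)OCc2ccc(OC)cc2)OC1)CO[Si](C)(C)C(C)(C)C | intermediate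
25 | 2-methoxyfuran | COc1ccco1 | starting material
26 | 4-methoxybenzyl (2R)-6-{(3E)-5-[(tert-butyldimethylsilyl)oxy]-4-methylpent-3-en-1-yl}-2-[2-(1-methoxy-7-oxabicyclo[2.2.1]hepta-2,5-dien-2-yl)-2-oxoethyl]-2,3,4,7-tetrahydrooxepine-2-carboxylate (bridgehead centres as a mixture) | C/C(=C\CCC1=CCC[C@@](CC(=O)C2=CC3C=CC2(OC)O3)(C(=O)OCc2ccc(OC)cc2)OC1)CO[Si](C)(C)C(C)(C)C | intermediate
27 | 4-methoxybenzyl (2R)-6-{(3E)-5-[(tert-butyldimethylsilyl)oxy]-4-methylpent-3-en-1-yl}-2-[2-(5-hydroxy-2-methoxyphenyl)-2-oxoethyl]-2,3,4,7-tetrahydrooxepine-2-carboxylate | C/C(=C\CCC1=CCC[C@@](CC(=O)c2cc(O)ccc2OC)(C(=O)OCc2ccc(OC)cc2)OC1)CO[Si](C)(C)C(C)(C)C | intermediate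
28 | 4-methoxybenzyl (2R)-2-[2-(5-hydroxy-2-methoxyphenyl)-2-oxoethyl]-6-[(3E)-5-hydroxy-4-methylpent-3-en-1-yl]-2,3,4,7-tetrahydrooxepine-2-carboxylate | C/C(=C\CCC1=CCC[C@@](CC(=O)c2cc(O)ccc2OC)(C(=O)OCc2ccc(OC)cc2)OC1)CO | intermediate
29 | (2E)-3-(4-hydroxyphenyl)prop-2-enoic acid (p-coumaric acid) | O=C(O)/C=C/c1ccc(O)cc1 | starting material
30 | 4-methoxybenzyl (2R)-2-[2-(5-hydroxy-2-methoxyphenyl)-2-oxoethyl]-6-[(3E)-5-{[(2E)-3-(4-hydroxyphenyl)prop-2-enoyl]oxy}-4-methylpent-3-en-1-yl]-2,3,4,7-tetrahydrooxepine-2-carboxylate | C/C(=C\CCC1=CCC[C@@](CC(=O)c2cc(O)ccc2OC)(C(=O)OCc2ccc(OC)cc2)OC1)COC(=O)/C=C/c1ccc(O)cc1 | intermediate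
31 | (2R)-2-[2-(2,5-dihydroxyphenyl)-2-oxoethyl]-6-[(3E)-5-{[(2E)-3-(4-hydroxyphenyl)prop-2-enoyl]oxy}-4-methylpent-3-en-1-yl]-2,3,4,7-tetrahydrooxepine-2-carboxylic acid (CNP0602535.1) | C/C(=C\CCC1=CCC[C@@](CC(=O)c2cc(O)ccc2O)(C(=O)O)OC1)COC(=O)/C=C/c1ccc(O)cc1 | target

Total step count: 18.
Longest linear sequence: 14 steps (steps 5 to 18, from (R)-malic acid 8). The side-chain bromide 7 is made in 4 steps (steps 1 to 4) and joins at step 12.

Steps most likely to fail

Step 15. The furan may be consumed by conjugate addition or by oligomerisation before it cycloadds, or the bridged adduct may open incompletely. The fallback makes the aryl–carbonyl bond with an organolithium and does not build the arene. It sets out from Weinreb amide 21 and comes back to the route at 28. Commercial 3-bromo-4-methoxyphenol is silylated (TBSCl, imidazole) to (3-bromo-4-methoxyphenoxy)(tert-butyl)dimethylsilane F1. Bromine–lithium exchange (n-BuLi, THF, –78 °C) gives {5-[(tert-butyldimethylsilyl)oxy]-2-methoxyphenyl}lithium F2. Added to 21 at –78 °C, this should give, through the same kind of chelated adduct as in step 14, the doubly silylated aryl ketone F3. Bu4NF buffered with acetic acid (THF, 0 °C) should then remove both silyl groups and deliver 28.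

Step 18. The boron Lewis acid may ionise the allylic ester or the allylic ring ether, or the ether cleavage may stay incomplete at the low temperature that protects them. The fallback replaces the single global step by two orthogonal operations. It sets out from 30 and comes back at 31. MgI2·OEt2 (Et2O/toluene, rt to 40 °C) should remove only the chelated ortho-methyl group by iodide attack within the magnesium chelate, giving the 4-methoxybenzyl ester of the target F4. Brønsted acidolysis (CF3CO2H, anisole, CH2Cl2, 0 °C) should then cleave the benzylic ester and give 31.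

Step 3. Wurtz coupling or cyclisation with loss of silanolate may erode the functionalised Grignard reagent, and a slow carbomagnesiation would waste it. The fallback carries out the carbomagnesiation with the simple, robust Grignard reagent and introduces the oxygen afterwards. It sets out from 1 and comes back at 7. Bromide 1 with Mg in THF gives (4-methylpent-3-en-1-yl)magnesium bromide F5, which adds to 4 under CuI catalysis to give 6-methyl-2-methylidenehept-5-en-1-ol F6. Appel bromination gives 2-(bromomethyl)-6-methylhepta-1,5-diene F7. SeO2/t-BuOOH should then oxidise the (E)-methyl group of the electron-richer trisubstituted olefin, the 1,1-disubstituted olefin being deactivated by its bromomethyl group, to give (2E)-6-(bromomethyl)-2-methylhepta-2,6-dien-1-ol F8. Silylation with TBSOTf and 2,6-lutidine at –78 °C gives 7.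

Further compounds
F1 | step 15 | (3-bromo-4-methoxyphenoxy)(tert-butyl)dimethylsilane | COc1ccc(O[Si](C)(C)C(C)(C)C)cc1Br
F2 | step 15 | {5-[(tert-butyldimethylsilyl)oxy]-2-methoxyphenyl}lithium | [Li]c1cc(O[Si](C)(C)C(C)(C)C)ccc1OC
F3 | step 15 | 4-methoxybenzyl (2R)-2-(2-{5-[(tert-butyldimethylsilyl)oxy]-2-methoxyphenyl}-2-oxoethyl)-6-{(3E)-5-[(tert-butyldimethylsilyl)oxy]-4-methylpent-3-en-1-yl}-2,3,4,7-tetrahydrooxepine-2-carboxylate | C/C(=C\CCC1=CCC[C@@](CC(=O)c2cc(O[Si](C)(C)C(C)(C)C)ccc2OC)(C(=O)OCc2ccc(OC)cc2)OC1)CO[Si](C)(C)C(C)(C)C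
F4 | step 18 | 4-methoxybenzyl (2R)-2-[2-(2,5-dihydroxyphenyl)-2-oxoethyl]-6-[(3E)-5-{[(2E)-3-(4-hydroxyphenyl)prop-2-enoyl]oxy}-4-methylpent-3-en-1-yl]-2,3,4,7-tetrahydrooxepine-2-carboxylate | C/C(=C\CCC1=CCC[C@@](CC(=O)c2cc(O)ccc2O)(C(=O)OCc2ccc(OC)cc2)OC1)COC(=O)/C=C/c1ccc(O)cc1
F5 | step 3 | (4-methylpent-3-en-1-yl)magnesium bromide | CC(C)=CCC[Mg]Br
F6 | step 3 | 6-methyl-2-methylidenehept-5-en-1-ol | CC(C)=CCCC(=C)CO
F7 | step 3 | 2-(bromomethyl)-6-methylhepta-1,5-diene | CC(C)=CCCC(=C)CBr
F8 | step 3 | (2E)-6-(bromomethyl)-2-methylhepta-2,6-dien-1-ol | C/C(=C\CCC(=C)CBr)CO
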